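## Structural features

The target is a 2-alkyl-4-acylphloroglucinol. Its single benzene ring (numbered here C1 to C6) carries the ten-carbon side chain at C1, hydroxyls at C2, C4 and C6, the only ring hydrogen at C3 and a 2-methylpropanoyl group at C5, whose carbonyl is chelated by the flanking phenols. The side chain (C1' to C8') is a hydrated geranyl unit joined through the saturated C1'H2–C2'H2 link, with a tertiary alcohol at C3' and a trisubstituted C6'=C7' alkene. C3' is the only stereocentre. It is (S) (OH > C2' arm > C4' arm > CH3), quaternary and isolated, and its two methylene arms differ only from the third atom on, so no reagent acting at C3' itself can tell them apart easily. The fragile groups are three: the tertiary alcohol, which under protic or Lewis acid ionises and is trapped by the C2 hydroxyl (2,2-dialkylchroman) or by the alkene; the alkene, which rules out hydrogenolysis; and the triphenol, which is air-sensitive once deprotonated. Because the three non-oxygenated ring carbons are interchangeable, only one substitution pattern is possible, so ring regiochemistry is not the problem. The real difficulty is to join an unactivated sp3 carbon to exactly one carbon of a threefold nucleophilic phloroglucinol and to end with three free phenols without acid, Lewis acid or hydrogen. The key step exploits the alternating oxygenation of the ring: C6–C1–C2–C3–C4–C5 plus the exocyclic acyl carbonyl is a folded tetraketide, so the C5–C6 bond can be made last by Claisen condensation of an open-chain 3,5,7-triketo ester released from a 2-pyrone.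

## Logic of the disconnections

**14 to 13.** The O–Si bond on the C3' oxygen is added in the retrosynthetic sense. The tertiary hydroxyl is masked because the preceding steps use amine catalysis and strong bases. The gain is a chain that cannot undergo retro-aldol cleavage or lactonise. The demand is removal by buffered fluoride, never acid.

**13 to 11 (through 12).** The ring bond C5–C6 is cut and the C6 carbonyl is tied to the C4 oxygen as an enol lactone. This turns the pentasubstituted arene into an isomeric, non-aromatic lactone that stores the ring carbons as a masked polyketide. In one sentence: the benzene ring is made last, by Claisen closure of 12, which methoxide releases from 11. The gain is that the ring, both carbon substituents and all three free hydroxyls arise in one operation with no phenol protecting group. The demand is that ring opening and Claisen closure beat aldol closure and retro-Claisen scission.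

**11 to 8 and 9.** The bond between ring carbon C5 (the 6-methyl carbon of 8) and the acyl carbonyl is cut. That methyl carbon is the terminus of an extended dienolate and the acyl group comes from a simple amide. The gain is a convergent, one-step introduction of the whole 2-methylpropanoyl unit. The demand is C-acylation at the terminal carbon and a single addition.

**8 to 5 and 6.** The C1–C1' bond is cut. In 6 this carbon is the only nucleophilic carbon, flanked by the lactone carbonyl and the enol, so mono-alkylation is site-defined, unlike in a phloroglucinol. It is done reductively with an aldehyde to avoid O-alkylation. The gain is that 6 is a purchasable triketide. The demand is that the condensation adduct 7 is reduced faster than it adds a second 6 or loses silanol.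

**5 to 4 to 3.** Only the oxidation level at C1' and the silyl groups change. The demand is to tell the primary oxygen from the tertiary one.

**3 to 2 to 1.** The C2'–H bond (from hydride) and the epoxide C–O bonds are cut. The stereocentre C3' comes from face-selective epoxidation of the C2'=C3' alkene of 1, directed by the allylic hydroxyl. The gain is that the problem of telling two methylene arms apart becomes an alkene-face problem solved by a chiral catalyst. The demand is that hydride attacks C2' only, so that the C3'–O bond is never broken.

## Other disconnections considered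

Alternative 1: Cut the bond between ring carbon C1 and C1' (the first plan that comes to mind). The forward key step is a B-alkyl Suzuki–Miyaura coupling of aryl bromide A1 (from phloroglucinol by acylation, bromination and protection as the tris(methoxymethyl) ether) with alkylborane A2 (from 9-BBN hydroboration of the silyl-protected chiral terminal alkene), giving A3. The chosen plan is preferred on three grounds. The arene must first be acylated, halogenated and triply protected. The coupling is at a carbon with two ortho substituents. The three acetal ethers must finally be removed with acid, which is exactly the condition under which the C3' alcohol ionises toward the chroman. Direct base alkylation of the unprotected acylphloroglucinol avoids the protecting groups but meets O-alkylation, polyalkylation and dearomatisation with an unactivated primary halide.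

Alternative 2: Cut the C2'–C3' bond and set the stereocentre in the same event. The forward key step is lithiation–borylation. The hindered secondary benzoate A4 (from commercial (S)-sulcatol) is deprotonated at the carbinol carbon, captured by boronic ester A5, and converted by stereospecific 1,2-metallate rearrangement into tertiary boronic ester A6, which is oxidised to the alcohol. The idea is attractive because a secondary carbinol is easy to obtain enantiopure. However, deprotonation of a non-benzylic dialkyl benzoate is slow and sensitive. The aryl ketone cannot be present, so acylation and three O-demethylations would follow on a molecule that then carries the acid-labile alcohol. The route is clearly longer.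

Alternative 3: Cut the C3'–O bond. The forward key step is an enzymatic Markovnikov hydration of the C2'=C3' alkene of geranyl compound A7 (two steps from phloroglucinol) by a hydratase (hydro-lyase), of the kind that hydrates prenyl side chains of phenols or interconverts myrcene and linalool. It is the shortest plan on paper. The known enzymes of this class are narrow in substrate. The enzyme would have to choose between two trisubstituted alkenes and between two faces next to a bulky arene, and hydration equilibria are unfavourable. The step would therefore rest on enzyme discovery, not on a defensible mechanism-based expectation.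

Key step: step 7

Remark on the chemistry: C3' is quaternary and is never ionised after step 1, so the enantiomeric purity of 14 equals that of 2. If the epoxidation falls short, 2 or 3 would be enriched through a crystalline ester before going on.

## Route

Step 1
Reactants: 1 geraniol [(2E)-3,7-dimethylocta-2,6-dien-1-ol]
Product: 2 [(2S,3S)-3-methyl-3-(4-methylpent-3-en-1-yl)oxiran-2-yl]methanol
Conditions: Ti(OiPr)4 (5 mol %), L-(+)-diethyl tartrate (6 mol %), t-BuOOH (2 equiv), 4 Å molecular sieves, CH2Cl2, −20 °C
Reagents that add atoms: tert-butyl hydroperoxide, CC(C)(C)OO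
Why: Sharpless asymmetric epoxidation; the catalyst formed from Ti(OiPr)4 and the tartrate binds the allylic alcohol and delivers the peroxide oxygen to one face of the 2,3-alkene, L-(+)-tartrate giving the (2S,3S)-epoxide, while the 6,7-alkene has no directing hydroxyl and is left alone. This face selection sets the future C3' stereocentre.

Step 2
Reactants: 2 [(2S,3S)-3-methyl-3-(4-methylpent-3-en-1-yl)oxiran-2-yl]methanol
Product: 3 (3S)-3,7-dimethyloct-6-ene-1,3-diol
Conditions: NaAlH2(OCH2CH2OMe)2, THF, 0 °C to rt; aqueous Rochelle salt work-up
Reagents that add atoms: none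
Why: Hydroxyl-directed hydride opening of a 2,3-epoxy alcohol; the aluminium alkoxide formed at the C1 hydroxyl delivers hydride intramolecularly to C2, which is also the less substituted epoxide carbon, so the 1,3-diol should form. The C3–O bond is not broken, so the stereocentre is retained.

Step 3
Reactants: 3 (3S)-3,7-dimethyloct-6-ene-1,3-diol
Product: 4 (3S)-3,7-dimethyl-1,3-bis(triethylsilyloxy)oct-6-ene
Conditions: Et3SiOTf (2.5 equiv), 2,6-lutidine, CH2Cl2, −78 to 0 °C
Reagents that add atoms: triethylsilyl trifluoromethanesulfonate, CC[Si](CC)(CC)OS(=O)(=O)C(F)(F)F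
Why: Silylation with a silyl triflate, which is reactive enough for the hindered tertiary alcohol as well as the primary one; the hindered pyridine base keeps the medium free of acid.

Step 4
Reactants: 4 (3S)-3,7-dimethyl-1,3-bis(triethylsilyloxy)oct-6-ene
Product: 5 (3S)-3,7-dimethyl-3-(triethylsilyloxy)oct-6-enal
Conditions: (COCl)2, DMSO, CH2Cl2, −78 to −30 °C; then Et3N, −78 to 0 °C
Reagents that add atoms: none
Why: Swern oxidation applied directly to a primary triethylsilyl ether; the chlorosulfonium salt cleaves the unhindered primary O–Si bond and forms the alkoxysulfonium ion, which the base converts into the aldehyde. The tertiary silyl ether is too hindered to react.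

Step 5
Reactants: 5 (3S)-3,7-dimethyl-3-(triethylsilyloxy)oct-6-enal; 6 4-hydroxy-6-methyl-2H-pyran-2-one (triacetic acid lactone)
Product: 8 3-[(3S)-3,7-dimethyl-3-(triethylsilyloxy)oct-6-en-1-yl]-4-hydroxy-6-methyl-2H-pyran-2-one, via alkylidene pyrandione 7 (not isolated)
Conditions: diethyl 2,6-dimethyl-1,4-dihydropyridine-3,5-dicarboxylate (Hantzsch ester, 1.1 equiv), L-proline (20 mol %), CH2Cl2, rt
Reagents that add atoms: none
Why: Three-component reductive alkylation (Knoevenagel condensation, then transfer hydrogenation by the Hantzsch ester); C3 of 6 is its only carbon nucleophile, and conjugate hydride transfer to the strongly electrophilic alkylidene 7 should be faster than addition of a second 6 or loss of silanol. C-alkylation is thus obtained without any O-alkylation, and no stereocentre is touched.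

Step 6
Reactants: 8 3-[(3S)-3,7-dimethyl-3-(triethylsilyloxy)oct-6-en-1-yl]-4-hydroxy-6-methyl-2H-pyran-2-one; 9 N-methoxy-N,2-dimethylpropanamide
Product: 11 3-[(3S)-3,7-dimethyl-3-(triethylsilyloxy)oct-6-en-1-yl]-4-hydroxy-6-(3-methyl-2-oxobutyl)-2H-pyran-2-one, via dilithio dianion 10 (not isolated)
Conditions: LiN(iPr)2 (2.3 equiv), THF–DMPU, −78 °C; then 9, −78 to 0 °C; aqueous NH4Cl
Reagents that add atoms: none
Why: C-acylation of a dianion with a Weinreb amide; the first equivalent of base removes the 4-OH proton and the second a proton of the 6-methyl group, giving the extended dienolate 10, whose terminal carbon is the most nucleophilic site. The stable N-methoxy-N-methyl tetrahedral chelate stops the reaction at the ketone stage and keeps the acidic product from quenching 10.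

Step 7
Reactants: 11 3-[(3S)-3,7-dimethyl-3-(triethylsilyloxy)oct-6-en-1-yl]-4-hydroxy-6-(3-methyl-2-oxobutyl)-2H-pyran-2-one
Product: 13 1-{3-[(3S)-3,7-dimethyl-3-(triethylsilyloxy)oct-6-en-1-yl]-2,4,6-trihydroxyphenyl}-2-methylpropan-1-one, via triketo ester 12 (not isolated)
Conditions: Mg(OMe)2 (5 equiv), degassed MeOH, reflux, argon; then cold aqueous NH4Cl to pH 5–6
Reagents that add atoms: none
Why: Mg(OMe)2 deprotonates the 4-hydroxyl and the doubly activated 6-CH2 of 11, and methoxide adds to the lactone carbonyl and opens the pyrone to the triketo ester 12, held as a magnesium enolate of its 3,5,7-tricarbonyl array. The enolate carbon C6 of 12 (between the C5 and C7 carbonyls) then attacks the ester carbonyl C1 in a Claisen (Dieckmann-type) condensation, a 6-(enolexo)-exo-trig closure that forms the C5–C6 bond of the benzene ring (ring numbering of 14); loss of methoxide gives a 2-acylcyclohexane-1,3,5-trione that tautomerises to the aromatic triphenoxide, which makes the sequence irreversible. The closest known reaction type is the biomimetic conversion of 6-(2-oxoalkyl)-4-hydroxy-2-pyrones and of 3,5,7-triketo esters into acylphloroglucinols by Mg(OMe)2 in methanol, the laboratory counterpart of the Claisen cyclisation of phloroglucinol-forming polyketide synthases. The selectivity needed is Claisen closure (C6 to C1) over the aldol closure (C2 to C7) that turns unsubstituted triketo esters into resorcylates; here the side chain on C2 makes the aldol adduct quaternary at C2, so it cannot dehydrate to an arene and can only revert, and the isopropyl group shields the C7 ketone. Pyrone, open chain and aldol adduct are all in equilibrium under the conditions, so material should drain through the single aromatic exit. No new stereocentre is formed, the epimeric C2 of 12 becomes sp2, and the quaternary C3' centre, its silyl ether and the alkene see only base. The three phenols emerge free, so no phenol protecting group is needed at any stage.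

Step 8
Reactants: 13 1-{3-[(3S)-3,7-dimethyl-3-(triethylsilyloxy)oct-6-en-1-yl]-2,4,6-trihydroxyphenyl}-2-methylpropan-1-one
Product: 14 1-{3-[(3S)-3-hydroxy-3,7-dimethyloct-6-en-1-yl]-2,4,6-trihydroxyphenyl}-2-methylpropan-1-one
Conditions: Bu4NF (2 equiv), AcOH (2 equiv), THF, 0 °C to rt, argon
Reagents that add atoms: none
Why: Fluoride-mediated desilylation buffered with acetic acid; formation of the Si–F bond cleaves the tertiary silyl ether under near-neutral conditions, so the tertiary alcohol is not ionised, no chroman can form and the stereocentre is untouched.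

## Compound list

1 | geraniol, (2E)-3,7-dimethylocta-2,6-dien-1-ol | CC(C)=CCC/C(C)=C/CO | starting material
2 | [(2S,3S)-3-methyl-3-(4-methylpent-3-en-1-yl)oxiran-2-yl]methanol | CC(C)=CCC[C@]1(C)O[C@H]1CO | intermediate
3 | (3S)-3,7-dimethyloct-6-ene-1,3-diol | CC(C)=CCC[C@](C)(O)CCO | intermediate
4 | (3S)-3,7-dimethyl-1,3-bis(triethylsilyloxy)oct-6-ene | CC(C)=CCC[C@](C)(O[Si](CC)(CC)CC)CCO[Si](CC)(CC)CC | intermediate
5 | (3S)-3,7-dimethyl-3-(triethylsilyloxy)oct-6-enal | CC(C)=CCC[C@](C)(O[Si](CC)(CC)CC)CC=O | intermediate
6 | 4-hydroxy-6-methyl-2H-pyran-2-one (triacetic acid lactone) | CC1=CC(O)=CC(=O)O1 | starting material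
7 | 3-[(3S)-3,7-dimethyl-3-(triethylsilyloxy)oct-6-en-1-ylidene]-6-methyl-2H-pyran-2,4(3H)-dione (not isolated) | CC(C)=CCC[C@](C)(O[Si](CC)(CC)CC)CC=C1C(=O)C=C(C)OC1=O | intermediate
8 | 3-[(3S)-3,7-dimethyl-3-(triethylsilyloxy)oct-6-en-1-yl]-4-hydroxy-6-methyl-2H-pyran-2-one | CC(C)=CCC[C@](C)(O[Si](CC)(CC)CC)CCC1=C(O)C=C(C)OC1=O | intermediate
9 | N-methoxy-N,2-dimethylpropanamide | CC(C)C(=O)N(C)OC | starting material
10 | dilithium salt of 8 deprotonated at the 4-hydroxyl and at the 6-methyl group (not isolated) | CC(C)=CCC[C@](C)(O[Si](CC)(CC)CC)CCC1=C([O-])C=C([CH2-])OC1=O.[Li+].[Li+] | intermediate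
11 | 3-[(3S)-3,7-dimethyl-3-(triethylsilyloxy)oct-6-en-1-yl]-4-hydroxy-6-(3-methyl-2-oxobutyl)-2H-pyran-2-one | CC(C)=CCC[C@](C)(O[Si](CC)(CC)CC)CCC1=C(O)C=C(CC(=O)C(C)C)OC1=O | intermediate
12 | methyl 2-[(3S)-3,7-dimethyl-3-(triethylsilyloxy)oct-6-en-1-yl]-8-methyl-3,5,7-trioxononanoate, epimers at C2, formed as its magnesium enolate (not isolated) | CC(C)=CCC[C@](C)(O[Si](CC)(CC)CC)CCC(C(=O)OC)C(=O)CC(=O)CC(=O)C(C)C | intermediate
13 | 1-{3-[(3S)-3,7-dimethyl-3-(triethylsilyloxy)oct-6-en-1-yl]-2,4,6-trihydroxyphenyl}-2-methylpropan-1-one | CC(C)=CCC[C@](C)(O[Si](CC)(CC)CC)CCc1c(O)cc(O)c(C(=O)C(C)C)c1O | intermediate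
14 | 1-{3-[(3S)-3-hydroxy-3,7-dimethyloct-6-en-1-yl]-2,4,6-trihydroxyphenyl}-2-methylpropan-1-one | CC(C)=CCC[C@](C)(O)CCc1c(O)cc(O)c(C(=O)C(C)C)c1O | target

## Step count and least certain steps

Total step count: 8. Longest linear sequence: 8 steps (1 to 14); 6 and 9 are purchased.

**Step 7 (key step).** The lactone of the doubly deprotonated pyrone may open slowly. Once the chain is open, methanolysis of the polyketone (retro-Claisen scission next to the branched carbon) may outrun the Claisen closure onto the hindered, alpha-branched ester. Air oxidation of the triphenoxide is a further loss channel. The fallback gives up ring construction and returns to arene functionalisation; it sets out from 3 and comes back at 13.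
- Selective iodination of the primary hydroxyl of 3 (iodine, PPh3, imidazole) would give (3S)-1-iodo-3,7-dimethyloct-6-en-3-ol F1.
- Silylation (Et3SiOTf, 2,6-lutidine) would give triethyl{[(3S)-1-iodo-3,7-dimethyloct-6-en-3-yl]oxy}silane F2.
- Zinc insertion (Zn dust, LiCl, THF) would give [(3S)-3,7-dimethyl-3-(triethylsilyloxy)oct-6-en-1-yl]zinc iodide F3.
- In parallel, 2-methyl-1-(2,4,6-trihydroxyphenyl)propan-1-one F4 (purchased, or made by Friedel–Crafts acylation of phloroglucinol) would be monobrominated with N-bromosuccinimide to 1-(3-bromo-2,4,6-trihydroxyphenyl)-2-methylpropan-1-one F5.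
- Acetylation (Ac2O, pyridine, DMAP) would give 2-bromo-4-(2-methylpropanoyl)benzene-1,3,5-triyl triacetate F6.
- Negishi coupling of F3 with F6 (Pd(OAc)2, SPhos, THF) would give 2-[(3S)-3,7-dimethyl-3-(triethylsilyloxy)oct-6-en-1-yl]-4-(2-methylpropanoyl)benzene-1,3,5-triyl triacetate F7.
- Methanolysis of the three acetates (K2CO3, MeOH) would give 13, which goes on to step 8.

**Step 5.** Loss of silanol by beta-elimination at the iminium, enamine or alkylidene stage would lead to conjugated dienyl products. A second molecule of 6 may also add to 7 before hydride transfer. The fallback replaces the condensation by enolate alkylation and builds the pyrone afterwards; it sets out from 3, passes through iodide F2 (prepared as described for step 7) and comes back at 8.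
- Alkylation of methyl acetoacetate with F2 (NaH, THF–DMF) would give methyl (5S)-2-acetyl-5,9-dimethyl-5-(triethylsilyloxy)dec-8-enoate F8.
- Acylation of its dianion (NaH, then n-BuLi) with N-methoxy-N-methylacetamide would give methyl 2-[(3S)-3,7-dimethyl-3-(triethylsilyloxy)oct-6-en-1-yl]-3,5-dioxohexanoate F9.
- Lactonisation (DBU, toluene, reflux) would give 8.

**Step 6.** Incomplete formation or aggregation of the dianion, competing O-acylation at the 4-oxide, and proton transfer from the amide are the likely failures. The fallback lowers the oxidation level of the electrophile; it sets out from 8 and comes back at 11. The dianion 10 would be trapped with 2-methylpropanal to give 3-[(3S)-3,7-dimethyl-3-(triethylsilyloxy)oct-6-en-1-yl]-4-hydroxy-6-(2-hydroxy-3-methylbutyl)-2H-pyran-2-one F10 (both epimers at the new carbinol are usable). Oxidation of the secondary alcohol with Dess–Martin periodinane buffered with NaHCO3 would give 11.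

**Step 4.** Cleavage of the primary silyl ether may be incomplete at low temperature, and adventitious HCl may partly remove the tertiary silyl group. The fallback separates the two events; it sets out from 4 and comes back at 5. Selective methanolysis of the primary silyl ether (pyridinium 4-toluenesulfonate, MeOH–CH2Cl2, 0 °C) would give (3S)-3,7-dimethyl-3-(triethylsilyloxy)oct-6-en-1-ol F11. Oxidation with Dess–Martin periodinane and NaHCO3 would give 5.

## Further compounds

F1 | step 7 | (3S)-1-iodo-3,7-dimethyloct-6-en-3-ol | CC(C)=CCC[C@](C)(O)CCI
F2 | step 7 | triethyl{[(3S)-1-iodo-3,7-dimethyloct-6-en-3-yl]oxy}silane | CC(C)=CCC[C@](C)(O[Si](CC)(CC)CC)CCI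
F3 | step 7 | [(3S)-3,7-dimethyl-3-(triethylsilyloxy)oct-6-en-1-yl]zinc iodide | CC(C)=CCC[C@](C)(O[Si](CC)(CC)CC)CC[Zn]I
F4 | step 7 | 2-methyl-1-(2,4,6-trihydroxyphenyl)propan-1-one | CC(C)C(=O)c1c(O)cc(O)cc1O
F5 | step 7 | 1-(3-bromo-2,4,6-trihydroxyphenyl)-2-methylpropan-1-one | CC(C)C(=O)c1c(O)cc(O)c(Br)c1O
F6 | step 7 | 2-bromo-4-(2-methylpropanoyl)benzene-1,3,5-triyl triacetate | CC(C)C(=O)c1c(OC(C)=O)cc(OC(C)=O)c(Br)c1OC(C)=O
F7 | step 7 | 2-[(3S)-3,7-dimethyl-3-(triethylsilyloxy)oct-6-en-1-yl]-4-(2-methylpropanoyl)benzene-1,3,5-triyl triacetate | CC(C)=CCC[C@](C)(O[Si](CC)(CC)CC)CCc1c(OC(C)=O)cc(OC(C)=O)c(C(=O)C(C)C)c1OC(C)=O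
F8 | step 5 | methyl (5S)-2-acetyl-5,9-dimethyl-5-(triethylsilyloxy)dec-8-enoate | CC(C)=CCC[C@](C)(O[Si](CC)(CC)CC)CCC(C(C)=O)C(=O)OC
F9 | step 5 | methyl 2-[(3S)-3,7-dimethyl-3-(triethylsilyloxy)oct-6-en-1-yl]-3,5-dioxohexanoate | CC(C)=CCC[C@](C)(O[Si](CC)(CC)CC)CCC(C(=O)CC(C)=O)C(=O)OC
F10 | step 6 | 3-[(3S)-3,7-dimethyl-3-(triethylsilyloxy)oct-6-en-1-yl]-4-hydroxy-6-(2-hydroxy-3-methylbutyl)-2H-pyran-2-one | CC(C)=CCC[C@](C)(O[Si](CC)(CC)CC)CCC1=C(O)C=C(CC(O)C(C)C)OC1=O
F11 | step 4 | (3S)-3,7-dimethyl-3-(triethylsilyloxy)oct-6-en-1-ol | CC(C)=CCC[C@](C)(O[Si](CC)(CC)CC)CCO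
A1 | alternative 1 | 1-[3-bromo-2,4,6-tris(methoxymethoxy)phenyl]-2-methylpropan-1-one | CC(C)C(=O)c1c(OCOC)cc(OCOC)c(Br)c1OCOC
A2 | alternative 1 | 9-[(3R)-3,7-dimethyl-3-(triethylsilyloxy)oct-6-en-1-yl]-9-borabicyclo[3.3.1]nonane | CC(C)=CCC[C@](C)(O[Si](CC)(CC)CC)CCB1C2CCCC1CCC2
A3 | alternative 1 | 1-{3-[(3S)-3,7-dimethyl-3-(triethylsilyloxy)oct-6-en-1-yl]-2,4,6-tris(methoxymethoxy)phenyl}-2-methylpropan-1-one | CC(C)=CCC[C@](C)(O[Si](CC)(CC)CC)CCc1c(OCOC)cc(OCOC)c(C(=O)C(C)C)c1OCOC
A4 | alternative 2 | (2S)-6-methylhept-5-en-2-yl 2,4,6-tri(propan-2-yl)benzoate | CC(C)=CCC[C@H](C)OC(=O)c1c(C(C)C)cc(C(C)C)cc1C(C)C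
A5 | alternative 2 | 4,4,5,5-tetramethyl-2-[2-(2,4,6-trimethoxyphenyl)ethyl]-1,3,2-dioxaborolane | COc1cc(OC)c(CCB2OC(C)(C)C(C)(C)O2)c(OC)c1
A6 | alternative 2 | 2-[(3R)-3,7-dimethyl-1-(2,4,6-trimethoxyphenyl)oct-6-en-3-yl]-4,4,5,5-tetramethyl-1,3,2-dioxaborolane | CC(C)=CCC[C@](C)(B1OC(C)(C)C(C)(C)O1)CCc1c(OC)cc(OC)cc1OC
A7 | alternative 3 | 1-{3-[(2E)-3,7-dimethylocta-2,6-dien-1-yl]-2,4,6-trihydroxyphenyl}-2-methylpropan-1-one | CC(C)=CCC/C(C)=C/Cc1c(O)cc(O)c(C(=O)C(C)C)c1O
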